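**Remark on the target:** the oxirane is trans-fused to the seven-membered ring (oxygen bonded to C8 from the β-face and to C9 from the α-face), and it is made exactly as drawn from an (E)-configured C8=C9 bond, because syn epoxidation of the ring (Z)-alkene or backside closure within the ring could only give the cis-fused isomer; daucane numbering is used and β is the face of the C1 methyl group.

## Structural features

The target is a daucane: a cyclopentane (C1–C5) and a cycloheptane (C1, C5–C10) share the C1–C5 bond in a trans fusion, with the angular methyl on quaternary C1 (β) and H5 (α) on opposite faces. Eight stereocentres (C1, C2, C4, C5, C6, C8, C9, C10) form one unbroken array around this bond; C1 alone is flanked by three of them, and the 2-acetoxy, 4-hydroxy, 6-veratroyloxy and 10-hydroxy groups all lie on the α-face. The oxirane is trans-fused to the seven-membered ring: its oxygen is bonded to C8 from the β-side and to C9 from the α-side, C7 and C10 are trans on the three-membered ring, and the 8-methyl group is α. Such a ring is the oxide of an (E)-cycloheptene and carries roughly the extra strain of trans-bicyclo[5.1.0]octane, an isolable hydrocarbon; it cannot be reached by syn epoxidation of the ring (Z)-alkene or by backside closure of a halohydrin within the ring. The fragile groups are two different esters that must not be exchanged (the C2 acetate and the C10 hydroxyl are 1,3-syn, so acyl migration is possible), a strained 2,3-epoxy alcohol open to Payne rearrangement and acid opening, and a tertiary C4 alcohol that can dehydrate. Besides the oxirane, the real difficulty lies at the carbinol carbons C4 and C10: at C4 the isopropyl group must stand cis to the C5–C6 bond, on the face that a nucleophile adding to a C4 ketone avoids, and at C10 hydride must enter syn to the angular methyl. The key step exploits the fact that C1, C5 and C6 are the β-carbon, the α-carbon and the aldol carbon of a C4 carbonyl inside the five-membered ring, with the C1 methyl trans to the C2 oxygen, so that a cyclopentenone carrying the C2 silyloxy group can take up methyl at C1 and an aldehyde at C5 in one operation; the C6 hydroxyl it leaves is the tether for C4, and the alkene of the aldehyde is the handle for the seven-membered ring and for the (E)-alkene.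

## Logic of the disconnections

34 to 33: the acyl–oxygen bond of the C2 acetate is cut last. This removes one of the two esters and leaves three hydroxyls, of which only the one at C2 is secondary and unhindered. The forward step must acylate O2 and leave the C10 hydroxyl (neopentyl, next to the oxirane) and the tertiary C4 hydroxyl free, without acid.

33 to 32 to 31: both C–O bonds of the oxirane are cut, then the E geometry of C8=C9 is relaxed to Z. A trans-fused oxirane can only come from syn transfer of one oxygen atom to an (E)-double bond, so the two oxirane centres are traced to the helicity of 32, and that helicity is dictated by the trans ring fusion. The gain is that everything up to 31 is the chemistry of an ordinary cycloheptene. The forward steps must drive an uphill Z to E isomerisation, hold the (E)-isomer, and deliver oxygen faster than it reverts.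

31 to 29 to 28: the C10–H bond is cut (carbinol to carbonyl), then the O–Si bond at C2. 28 has no C10 centre, and in 29 the free C2 hydroxyl is 1,3 to the carbonyl through C1, so a boron chelate can hold the α-face and send hydride to the β-face. The forward reduction must be 1,2-selective and must override approach anti to the angular methyl.

28 to 27 to 26: the C8=C9 double bond is cut (olefin metathesis) after C10 is adjusted to the alcohol level. The seven-membered ring opens to a cyclopentane with two trans-disposed arms, each ending in an alkene, and the position of the ring alkene is fixed without any isomerisation. The forward step must close a trans-fused cycloheptene with a trisubstituted double bond.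

26 to 25 to 24 to 23: the C9–C10 bond is cut to a vinyl nucleophile and a neopentyl aldehyde, and C10 is taken back to the alcohol and its 4-methoxybenzyl (PMB) ether. The configuration formed at C10 is irrelevant because it is erased in 28. The forward addition must spare the aryl ester, and the ether must come off oxidatively beside a silyl ether and an alkene.

23 to 21 and 22: the ester C–O bond at C6 is cut. Installing the veratrate early makes it the protecting group for C6 through both later oxidations. The forward step must distinguish the secondary C6 hydroxyl from the tertiary C4 hydroxyl.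

21 to 19 to 17 to 15 and 16: a carboxyl carbon is put back on the isopropyl methine and tied to O6 as a lactone, then the C4–C bond is cut to give back the C4 ketone, then the ester bond to O6. A free isopropyl nucleophile would attack the ketone of 15 anti to the C5 side chain and give the C4 epimer; a nucleophile tethered to O6 can only reach the face of the C5–C6 bond. C4 is thereby traced to C6. The forward steps need an enolate formed by reduction and not by base, and a decarboxylation that never passes through the free acid.

15 to 8, 12 and 10 (key disconnection): the C1–CH3 and C5–C6 bonds are cut. Three contiguous stereocentres, one of them quaternary, are traced to a single silyloxy stereocentre and three simple components. The forward step needs conjugate addition at a fully substituted β-carbon, a regiochemically stable enolate, and anti aldol selectivity.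

8 to 7 to 4 and 6 (from 3 through 5): the C1–C10 bond and the C1=C5 unsaturation are cut. An alkoxymethyl cuprate adds to the commercial enone, and dehydrogenation of the trapped silyl enol ether restores the enone with the new arm on the β-carbon. The forward sequence must avoid loss of the silyloxy group from the intermediate enolate.

3 to 1 and 2; 10 to 9; 12 to 11: an ether C–O bond, an oxidation level and a cuprate are traced to commercial materials. The only demand is that the β,γ-unsaturated aldehyde is not isomerised into conjugation.

## Other disconnections considered

Alternative 1: The seven-membered ring is cut at C6–C7 and C9–C10. This leaves the cyclopentane-1,2-dicarbaldehyde A1 (C6 and C10 as formyl groups, C2 acetate and C4 silyl ether in place) and the bifunctional three-carbon reagent A2, an allylic iodide and an allylsilane in one molecule. In the forward sense indium metal should join the iodide end of A2 to the more accessible C6 aldehyde (Barbier allylation), and BF3·OEt2 should then close the silane end onto the neopentyl C10 aldehyde (Hosomi–Sakurai reaction) to give the methylene hydroazulene diol A3.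
- In its favour: it is convergent, forms two skeletal bonds and closes the seven-membered ring, which the chosen key step does not do. On ring construction it is the better plan.
- Against it: A1 is fragile (H5 is α to a formyl group and the C4 silyloxy group is β to it, so epimerisation and elimination threaten). A1 must already contain C1, C2, C4 and C5, so the hard stereochemical work, including the isopropyl carbinol, is only moved into its preparation.
- The two new carbinols C6 and C10 form through open transition states under substrate control alone, and they appear as two free secondary hydroxyls that need different fates.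
- The exocyclic methylene of A3 must still be moved to C8=C9, with two endocyclic positions available; the trans-fused oxirane then demands the same (E)-alkene end game, so on that point the two plans are equal.
- Comparison: the chosen aldol sets C5 and C6 through a closed transition state. The alternative would be shorter after the annulation and longer before it, so the overall count is judged comparable, with more stereochemical risk.

Alternative 2: The five-membered ring is cut at C3–C4. The forward step is Rh2(OAc)4-catalysed loss of nitrogen from the acyclic α-diazoketone A4, with insertion of the C3 carbene carbon into the C4–H bond, which is tertiary and activated by the silyloxy group; this five-membered-ring-forming insertion gives cyclopentanone A5.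
- In its favour: insertion proceeds with retention, so the tertiary C4 centre comes stereospecifically from a secondary carbinol in one step. For C4 this is better than the chosen plan, which needs a tether and three steps to place isopropyl on the hindered face.
- It is the equal of the chosen plan in delivering the cyclopentane with C1, C4 and C5 defined.
- Against it: A4 needs an acyclic array of quaternary C1 next to C5 and C4, for which no short stereocontrolled access is evident. Insertion into the isopropyl methine C–H competes.
- In A5 the C2 oxygen is a ketone that must be reduced from the β-face next to the quaternary centre. The whole seven-membered ring (C7–C9 and the C6 and C10 carbinols) and the oxirane remain to be built from an ester and a silyl ether.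
- Comparison: on step economy the chosen plan is clearly ahead. The alternative trades a tether-controlled for a stereospecific event at one centre only.

Alternative 3: Both bonds from C1 to C5 and C10 are cut, which unravels the bicycle to the anisole-tethered diazoketone A6. Rh2(O2CCF3)4 should generate the carbene at C1, which adds to the C5–C10 bond of the arene; 6π electrocyclic opening of the cyclopropane so formed (Buchner reaction) gives the azulenone A7.
- In its favour: one catalytic step forms two skeletal bonds, both rings and the quaternary C1, from an aromatic precursor that already carries the C6 oxygen and the C8 methyl. In skeletal economy this is better than the chosen plan, whose key step closes no ring.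
- Against it: the methyl-substituted carbene can collapse by 1,2-hydrogen shift. Addition can occur at either ortho bond (C5–C10 or the methoxy-bearing C5–C6), and formal aromatic C–H substitution competes. The configuration at C1 would be induced only by the remote C4 centre.
- Most serious: A7 is a flat cycloheptatriene. C5 (trans fusion), C6, C10 and C2 must still be set, and one alkene out of three must be singled out and brought into the E geometry.
- Comparison: the chosen key step delivers C1, C5 and C6 with H5 α directly. A short way to the bicycle stands against a long and weakly controlled way from there to the target.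

Key step: step 5

## Route

Step 1
Reactants: 1 4-methoxybenzyl alcohol; 2 tributyl(iodomethyl)stannane
Product: 3 tributyl[(4-methoxybenzyloxy)methyl]stannane
Conditions: NaH, THF/DMF, 0 °C to rt
Reagents that add atoms: none
Why: Williamson ether synthesis; the sodium alkoxide displaces iodide from the primary, tin-activated carbon by SN2 substitution, and no stereocentre is involved.

Step 2
Reactants: 3 tributyl[(4-methoxybenzyloxy)methyl]stannane; 4 (R)-4-(tert-butyldimethylsilyloxy)cyclopent-2-en-1-one
Product: 7 trans-3,4-disubstituted trimethylsilyl enol ether, via alkoxymethyllithium 5 (not isolated), via dialkylcuprate 6 (not isolated)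
Conditions: n-BuLi, THF, −78 °C; CuBr·SMe2, −78 °C; TMSCl, then 4, −78 °C; NH4Cl/NH3 buffer work-up
Reagents that add atoms: chlorotrimethylsilane, C[Si](C)(C)Cl
Why: Tin–lithium exchange gives the α-alkoxymethyllithium 5, which CuBr·SMe2 converts into the lithium dialkylcuprate 6; conjugate addition to the enone occurs anti to the silyloxy group. TMSCl accelerates the addition and traps the enolate at once, which forestalls proton transfer and loss of silyloxide; the new stereocentre is removed in step 3.

Step 3
Reactants: 7 trans-3,4-disubstituted trimethylsilyl enol ether
Product: 8 (R)-4-(tert-butyldimethylsilyloxy)-3-[(4-methoxybenzyloxy)methyl]cyclopent-2-en-1-one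
Conditions: Pd(OAc)2, MeCN, rt
Reagents that add atoms: none
Why: Saegusa–Ito oxidation; the silyl enol ether gives a divalent palladium enolate, and β-hydride elimination of the only available β-hydrogen restores the enone with the alkoxymethyl arm on the β-carbon. The silyloxy stereocentre is not touched.

Step 4
Reactants: 9 3-methylbut-3-en-1-ol
Product: 10 3-methylbut-3-enal
Conditions: Dess–Martin periodinane, NaHCO3, CH2Cl2, 0 °C; used as a cold solution
Reagents that add atoms: none
Why: Dess–Martin oxidation under buffered, non-basic conditions should give the β,γ-unsaturated aldehyde without migration of the double bond into conjugation.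

Step 5
Reactants: 8 (R)-4-(tert-butyldimethylsilyloxy)-3-[(4-methoxybenzyloxy)methyl]cyclopent-2-en-1-one; 11 methyllithium; 10 3-methylbut-3-enal
Product: 15 aldol adduct with quaternary C1, via lithium dimethylcuprate 12 (not isolated), via lithium enolate 13 (not isolated), via chlorozinc enolate 14 (not isolated)
Conditions: CuI, Et2O, 0 °C; 8, −78 to −20 °C; ZnCl2 (THF), −78 °C; 10, −78 °C; aq NH4Cl
Reagents that add atoms: none
Why: The cuprate 12 forms a π-complex with the enone and adds oxidatively at C1 to a trivalent copper intermediate, whose reductive elimination makes the C1–CH3 bond and leaves the regiodefined lithium enolate 13 (O–C4=C5). Transmetalation with ZnCl2 gives the less basic chlorozinc enolate 14, which should not equilibrate to the C3 enolate (the path to loss of the C2 silyloxide) and which adds through C5 to the aldehyde in a closed six-membered Zimmerman–Traxler transition state. The closest known reaction type is the three-component coupling of 4-silyloxycyclopent-2-enones by cuprate conjugate addition and aldol trapping of the enolate. No ring is closed; two skeletal bonds (C1–CH3 and C5–C6) are formed. C1: the methyl group enters anti to the C2 silyloxy group, which leaves the CH2OPMB arm cis to that group. C5: the aldehyde approaches the enolate on the β-face, away from the CH2OPMB arm and the silyloxy group that both occupy the α-face, so the side chain is cis to the new methyl and H5 is α. C6: the cyclic enolate is necessarily E, and the chair transition state with the aldehyde substituent equatorial gives the anti aldol, which is the configuration required at C6. The step needs 1,4- over 1,2-addition at a fully substituted β-carbon and a kinetically intact enolate; the soft cuprate secures the first, and low temperature together with zinc the second.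

Step 6
Reactants: 15 aldol adduct with quaternary C1; 16 2-bromo-2-methylpropanoyl bromide
Product: 17 C6 2-bromo-2-methylpropanoate of the aldol adduct
Conditions: pyridine, CH2Cl2, −20 to 0 °C
Reagents that add atoms: none
Why: O-Acylation of the secondary C6 hydroxyl by the acyl bromide (nucleophilic acyl substitution); pyridine is too weak a base to enolise the ketone at C5 and expel the new acyloxy group, and no stereocentre changes.

Step 7
Reactants: 17 C6 2-bromo-2-methylpropanoate of the aldol adduct
Product: 19 cis-fused δ-lactone with the C4 carbinol, via samarium enolate 18 (not isolated)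
Conditions: SmI2 (2.2 equiv), THF, −78 °C; aq NH4Cl
Reagents that add atoms: none
Why: SmI2-promoted intramolecular Reformatsky reaction; two equivalents of divalent samarium reduce the tertiary α-bromo ester, far faster than the ketone, to the trivalent samarium enolate 18, which adds to the C4 carbonyl within a six-membered ring. The tether through O6 can reach only the β-face of C4, the face of the C5–C6 bond, so the lactone is cis-fused, the new C4–C bond is β and the C4 hydroxyl is α. This is the face that an external isopropyl nucleophile would avoid.

Step 8
Reactants: 19 cis-fused δ-lactone with the C4 carbinol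
Product: 21 C4,C6-diol with the 4β-isopropyl carbinol, via lithium carboxylate 20 (not isolated)
Conditions: LiOH, THF/H2O, rt; then [Ir(dF(CF3)ppy)2(dtbbpy)]PF6 (1 mol %), 2,4,6-triisopropylbenzenethiol (10 mol %), DMSO/H2O, blue LEDs, rt
Reagents that add atoms: none
Why: Saponification followed by photoredox hydrodecarboxylation; the excited trivalent iridium complex oxidises the carboxylate 20, CO2 is lost, and the tertiary radical takes a hydrogen atom from the thiol, which turns the carboxyl-bearing carbon into the isopropyl methine. The carboxylate is never acidified and so cannot relactonise; C4 is not touched, and this photocatalyst is not oxidising enough to attack the PMB ether.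

Step 9
Reactants: 21 C4,C6-diol with the 4β-isopropyl carbinol; 22 3,4-dimethoxybenzoyl chloride
Product: 23 C6 veratrate (6-O-(3,4-dimethoxybenzoyl) derivative of 21)
Conditions: Et3N, DMAP, CH2Cl2, 0 °C to rt
Reagents that add atoms: none
Why: DMAP-catalysed acylation (nucleophilic catalysis) of the secondary C6 hydroxyl; the tertiary C4 hydroxyl does not react under these conditions, and no stereocentre changes.

Step 10
Reactants: 23 C6 veratrate
Product: 24 C10 primary alcohol (CH2OH on C1)
Conditions: DDQ, CH2Cl2/pH 7 buffer, 0 °C
Reagents that add atoms: none
Why: Oxidative cleavage of the 4-methoxybenzyl ether (hydride abstraction at the electron-rich benzylic position, then hydrolysis of the oxocarbenium ion). The veratrate has no benzylic C–H and is deactivated by its carbonyl group, and the silyl ether and the alkene are inert.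

Step 11
Reactants: 24 C10 primary alcohol
Product: 25 C10 aldehyde (formyl group on C1)
Conditions: Dess–Martin periodinane, NaHCO3, CH2Cl2, 0 °C to rt
Reagents that add atoms: none
Why: Dess–Martin oxidation of the neopentyl primary alcohol; the tertiary hydroxyl is inert and the aldehyde cannot enolise (quaternary α-carbon). The bridged lactol with the C4 hydroxyl would be a strained 2-oxabicyclo[2.2.1]heptane and should not divert the oxidation.

Step 12
Reactants: 25 C10 aldehyde
Product: 26 C10 vinyl carbinol (both C10 epimers)
Conditions: CH2=CHMgBr, THF, −78 °C
Reagents that add atoms: vinylmagnesium bromide, C=C[Mg]Br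
Why: Grignard 1,2-addition to the non-enolisable aldehyde; at −78 °C the hindered, electron-rich aryl ester is much less electrophilic, and one equivalent of reagent is consumed by the tertiary hydroxyl. The C10 configuration is of no consequence because step 14 removes it.

Step 13
Reactants: 26 C10 vinyl carbinol
Product: 27 trans-fused cycloheptenol (C8=C9 alkene, 10-hydroxy, both C10 epimers)
Conditions: second-generation Grubbs catalyst (5 mol %), CH2Cl2, 40 °C
Reagents that add atoms: none
Why: Ring-closing olefin metathesis; the ruthenium alkylidene forms at the vinyl group and closes onto the 1,1-disubstituted alkene to give the trisubstituted cycloheptene with loss of ethylene. The trans ring fusion is fixed beforehand by the trans arrangement of the two arms on the cyclopentane, and free hydroxyls and esters are tolerated.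

Step 14
Reactants: 27 trans-fused cycloheptenol
Product: 28 enone (C10 ketone conjugated with C8=C9; 2α-OTBS)
Conditions: Dess–Martin periodinane, NaHCO3, CH2Cl2, rt
Reagents that add atoms: none
Why: Dess–Martin oxidation of the allylic alcohol; both C10 epimers converge on one enone, and the tertiary hydroxyl and the esters are inert.

Step 15
Reactants: 28 enone
Product: 29 2α-hydroxy enone
Conditions: HF·pyridine, THF, 0 °C to rt
Reagents that add atoms: none
Why: Fluoride-induced desilylation under weakly acidic conditions; a basic fluoride source is avoided because the product is a β-hydroxy ketone through quaternary C1 (retro-aldol) and the veratrate is a vinylogous β-leaving group of the enone.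

Step 16
Reactants: 29 2α-hydroxy enone
Product: 31 2α,4α,10α-triol with the C8=C9 (Z)-alkene, via diethylboron chelate 30 (not isolated)
Conditions: Et2BOMe, THF/MeOH, −78 °C; NaBH4; MeOH co-evaporation
Reagents that add atoms: none
Why: Narasaka–Prasad reduction; Et2BOMe ties the C2 oxygen and the C10 carbonyl into the six-membered chelate 30, which lies on the α-face with C5 pseudo-axial. External hydride should therefore add axially to the chelate from the β-face, giving the 10α-alcohol (1,3-syn to the C2 hydroxyl). The β,β-disubstituted enone is reduced 1,2, and the esters survive at −78 °C.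

Step 17
Reactants: 31 2α,4α,10α-triol with the C8=C9 (Z)-alkene
Product: 32 AgNO3 complex of the (E)-cycloheptene triol
Conditions: hν (254 nm), methyl benzoate, Et2O, −50 °C, closed-loop flow through AgNO3/SiO2; MeOH elution, −20 °C
Reagents that add atoms: silver nitrate, [Ag+].[O-][N+](=O)[O-]
Why: Sensitised Z to E photoisomerisation of a cycloheptene with silver capture; the excited aromatic ester lets the C8=C9 bond twist, and only the strained (E)-isomer binds AgNO3 strongly enough to stay on the column while the (Z)-isomer recirculates, which pulls the uphill equilibrium to one side. The trans ring fusion holds C6 on the β-side and C10 on the α-side of the ring, so the (E)-bond can bridge C7 and C10 only with C7 β and C10 α (8-methyl α, H9 β); the other helicity would twist the ring against its fusion. No stereocentre is touched, and the veratrate belongs to the same chromophore class as the sensitiser.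

Step 18
Reactants: 32 AgNO3 complex of the (E)-cycloheptene triol
Product: 33 trans-fused 8,9-epoxy triol (O–C8 β, O–C9 α)
Conditions: DMDO (acetone), CH2Cl2, −78 °C; Bu4NCl, −78 °C; Me2S quench
Reagents that add atoms: dimethyldioxirane, CC1(C)OO1
Why: Dioxirane epoxidation, a concerted syn oxygen transfer that keeps the alkene geometry, as in the conversion of (E)-cyclooctene into its trans-fused oxide; chloride strips the silver as AgCl and the strained π-bond is attacked at once on its only open face, the one turned away from the ring. Oxygen thus becomes bonded to C8 from the β-side and to C9 from the α-side, which sets both oxirane centres and leaves C7 and C10 trans on the three-membered ring. The reagent is neutral and its only by-product is acetone, so the strained epoxy alcohol meets neither acid nor base.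

Step 19
Reactants: 33 trans-fused 8,9-epoxy triol
Product: 34 target (2α-acetoxy-6α-(3,4-dimethoxybenzoyloxy)-trans-daucane-4α,10α-diol with the trans-fused 8,9-oxirane, 1β-methyl, 4β-isopropyl, 5α-H)
Conditions: Ac2O, pyridine, DMAP (cat.), CH2Cl2, −20 °C
Reagents that add atoms: acetic anhydride, CC(=O)OC(C)=O
Why: DMAP-catalysed site-selective acylation; the C2 hydroxyl is the most accessible secondary hydroxyl, whereas the C10 hydroxyl is flanked by quaternary C1 and the oxirane carbon and is hydrogen-bonded to the oxirane oxygen, and the C4 hydroxyl is tertiary. Pyridine at −20 °C forms no alkoxide, so neither Payne rearrangement nor opening of the strained oxirane is expected.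

## Compound list

1 | 4-methoxybenzyl alcohol | COc1ccc(CO)cc1 | starting material
2 | tributyl(iodomethyl)stannane | CCCC[Sn](CCCC)(CCCC)CI | starting material
3 | tributyl[(4-methoxybenzyloxy)methyl]stannane | CCCC[Sn](CCCC)(CCCC)COCc1ccc(OC)cc1 | intermediate
4 | (R)-4-(tert-butyldimethylsilyloxy)cyclopent-2-en-1-one | O=C1C[C@@H](O[Si](C)(C)C(C)(C)C)C=C1 | starting material
5 | (4-methoxybenzyloxy)methyllithium | [Li]COCc1ccc(OC)cc1 | intermediate (not isolated)
6 | lithium bis[(4-methoxybenzyloxy)methyl]cuprate | [Li+].COc1ccc(COC[Cu-]COCc2ccc(OC)cc2)cc1 | intermediate (not isolated)
7 | trans-3,4-disubstituted trimethylsilyl enol ether (4-silyloxy, 3-alkoxymethyl) | C[Si](C)(C)OC1=C[C@@H](COCc2ccc(OC)cc2)[C@H](O[Si](C)(C)C(C)(C)C)C1 | intermediate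
8 | (R)-4-(tert-butyldimethylsilyloxy)-3-[(4-methoxybenzyloxy)methyl]cyclopent-2-en-1-one | O=C1C=C(COCc2ccc(OC)cc2)[C@H](O[Si](C)(C)C(C)(C)C)C1 | intermediate
9 | 3-methylbut-3-en-1-ol | C=C(C)CCO | starting material
10 | 3-methylbut-3-enal | C=C(C)CC=O | intermediate
11 | methyllithium | C[Li] | starting material
12 | lithium dimethylcuprate | [Li+].C[Cu-]C | intermediate (not isolated)
13 | lithium enolate (O–C4=C5, quaternary C1) | [Li]OC1=C[C@](C)(COCc2ccc(OC)cc2)[C@H](O[Si](C)(C)C(C)(C)C)C1 | intermediate (not isolated)
14 | chlorozinc enolate | Cl[Zn]OC1=C[C@](C)(COCc2ccc(OC)cc2)[C@H](O[Si](C)(C)C(C)(C)C)C1 | intermediate (not isolated)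
15 | aldol adduct (C4 ketone; C1 with β-CH3 and α-CH2OPMB; 2α-OTBS; 5α-H; C5/C6 anti) | C=C(C)C[C@@H](O)[C@@H]1C(=O)C[C@@H](O[Si](C)(C)C(C)(C)C)[C@@]1(C)COCc2ccc(OC)cc2 | intermediate
16 | 2-bromo-2-methylpropanoyl bromide | CC(C)(Br)C(=O)Br | starting material
17 | C6 2-bromo-2-methylpropanoate of 15 | C=C(C)C[C@@H](OC(=O)C(C)(C)Br)[C@@H]1C(=O)C[C@@H](O[Si](C)(C)C(C)(C)C)[C@@]1(C)COCc2ccc(OC)cc2 | intermediate
18 | samarium enolate of the C6 ester (O–SmI2) | C=C(C)C[C@@H](OC(O[Sm](I)I)=C(C)C)[C@@H]1C(=O)C[C@@H](O[Si](C)(C)C(C)(C)C)[C@@]1(C)COCc2ccc(OC)cc2 | intermediate (not isolated)
19 | cis-fused δ-lactone (O6–CO–CMe2–C4, 4α-OH) | C=C(C)C[C@H]2OC(=O)C(C)(C)[C@]3(O)C[C@@H](O[Si](C)(C)C(C)(C)C)[C@@](C)(COCc4ccc(OC)cc4)[C@H]23 | intermediate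
20 | lithium carboxylate of the opened lactone | [Li+].C=C(C)C[C@@H](O)[C@@H]1[C@](O)(C(C)(C)C(=O)[O-])C[C@@H](O[Si](C)(C)C(C)(C)C)[C@@]1(C)COCc2ccc(OC)cc2 | intermediate (not isolated)
21 | C4,C6-diol (4α-hydroxy-4β-isopropyl, C6 hydroxyl free) | C=C(C)C[C@@H](O)[C@@H]1[C@](O)(C(C)C)C[C@@H](O[Si](C)(C)C(C)(C)C)[C@@]1(C)COCc2ccc(OC)cc2 | intermediate
22 | 3,4-dimethoxybenzoyl chloride | COc1ccc(C(=O)Cl)cc1OC | starting material
23 | C6 veratrate | C=C(C)C[C@@H](OC(=O)c2ccc(OC)c(OC)c2)[C@@H]1[C@](O)(C(C)C)C[C@@H](O[Si](C)(C)C(C)(C)C)[C@@]1(C)COCc3ccc(OC)cc3 | intermediate
24 | C10 primary alcohol | C=C(C)C[C@@H](OC(=O)c2ccc(OC)c(OC)c2)[C@@H]1[C@](O)(C(C)C)C[C@@H](O[Si](C)(C)C(C)(C)C)[C@@]1(C)CO | intermediate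
25 | C10 aldehyde | C=C(C)C[C@@H](OC(=O)c2ccc(OC)c(OC)c2)[C@@H]1[C@](O)(C(C)C)C[C@@H](O[Si](C)(C)C(C)(C)C)[C@@]1(C)C=O | intermediate
26 | C10 vinyl carbinol (both C10 epimers) | C=C(C)C[C@@H](OC(=O)c2ccc(OC)c(OC)c2)[C@@H]1[C@](O)(C(C)C)C[C@@H](O[Si](C)(C)C(C)(C)C)[C@@]1(C)C(O)C=C | intermediate
27 | trans-fused cycloheptenol (both C10 epimers) | COc1ccc(C(=O)O[C@@H]2CC(C)=CC(O)[C@]3(C)[C@H](O[Si](C)(C)C(C)(C)C)C[C@@](O)(C(C)C)[C@@H]23)cc1OC | intermediate
28 | enone (C10 ketone, C8=C9, 2α-OTBS) | COc1ccc(C(=O)O[C@@H]2CC(C)=CC(=O)[C@]3(C)[C@H](O[Si](C)(C)C(C)(C)C)C[C@@](O)(C(C)C)[C@@H]23)cc1OC | intermediate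
29 | 2α-hydroxy enone | COc1ccc(C(=O)O[C@@H]2CC(C)=CC(=O)[C@]3(C)[C@H](O)C[C@@](O)(C(C)C)[C@@H]23)cc1OC | intermediate
30 | diethylboron chelate of 29 (C2–O–BEt2 bound to the C10 carbonyl) | COc1ccc(C(=O)O[C@@H]2CC(C)=CC(=O)[C@]3(C)[C@H](OB(CC)CC)C[C@@](O)(C(C)C)[C@@H]23)cc1OC | intermediate (not isolated)
31 | 2α,4α,10α-triol with the C8=C9 (Z)-alkene (6-veratrate) | COc1ccc(C(=O)O[C@@H]2CC(C)=C[C@H](O)[C@]3(C)[C@H](O)C[C@@](O)(C(C)C)[C@@H]23)cc1OC | intermediate
32 | AgNO3 complex of the (E)-C8=C9 isomer of 31 (C7 β and C10 α across the double bond) | COc1ccc(C(=O)O[C@@H]2C/C(C)=C/[C@H](O)[C@]3(C)[C@H](O)C[C@@](O)(C(C)C)[C@@H]23)cc1OC.[Ag+].[O-][N+](=O)[O-] | intermediate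
33 | trans-fused 8,9-epoxy triol (O–C8 β, O–C9 α, 8-methyl α) | COc1ccc(C(=O)O[C@@H]2C[C@@]3(C)O[C@@H]3[C@H](O)[C@]3(C)[C@H](O)C[C@@](O)(C(C)C)[C@@H]23)cc1OC | intermediate
34 | target | COc1ccc(C(=O)O[C@@H]2C[C@@]3(C)O[C@@H]3[C@H](O)[C@]3(C)[C@H](OC(C)=O)C[C@@](O)(C(C)C)[C@@H]23)cc1OC | target

## Step count and least certain steps

Total step count: 19. Longest linear sequence: 18 steps (steps 1–3 and 5–19; step 4 supplies the aldehyde).

**Step 5 (key step).** The most likely failure is slow conjugate addition at the fully substituted β-carbon next to the silyloxy-bearing carbon. That would give the enolate time to equilibrate toward C3 and expel silyloxide, and incomplete anti selectivity at C6 in the aldol is a second risk. Fallback: setting out from 8, the addition of 12 is run with TMSCl, which accelerates it and captures the enolate as the trimethylsilyl enol ether F1. Treatment of F1 with methyllithium then regenerates 13 cleanly at low temperature, and transmetalation to 14 and addition of 10 bring the route back at 15. The two events are thus decoupled and each can be optimised on its own.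

**Step 18 (together with the capture in step 17).** This is the least certain part of the route. The (E)-cycloheptene is more strained than the eight-membered (E)-cycloalkenes on which this epoxidation is established, and here the ring also carries a trans-fused cyclopentane.
- Likely losses: weak retention of a trisubstituted, polar alkene on silver in step 17; thermal reversion to the (Z)-alkene once silver is removed, before oxygen transfer; opening or rearrangement of the strained oxirane during isolation.
- Any (Z)-alkene that re-forms reacts only slowly at −78 °C; if it does react it gives the cis-fused oxirane, which would have to be separated.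
- Fallback, without silver and without isolating a complex: setting out from 31, irradiation (254 nm, methyl benzoate, Et2O) at −78 °C to the photostationary state generates the (E)-alkene, the organic part of 32, which should persist at this temperature. DMDO is then added in the dark in portions at −78 °C and should consume only the strained isomer, which returns the route at 33. Unchanged 31 is recovered and recycled.

**Step 8.** The thiyl radical of the hydrogen-atom shuttle may add to the 1,1-disubstituted alkene (thiol–ene reaction), and the β-hydroxy ester may undergo retro-aldol cleavage during saponification. Fallback: the extra carbon is kept and deoxygenated, not excised. Setting out from 15, acylation with 2-bromopropanoyl bromide and pyridine gives the C6 2-bromopropanoate F2, and SmI2 at −78 °C gives the cis-fused α-methyl lactone F3 through the same tether (the new methine centre is irrelevant). LiBH4 opens F3 to the triol F4 with a CH(CH3)CH2OH group on C4. I2, PPh3 and imidazole convert only the primary hydroxyl into the iodide F5. Bu3SnH with AIBN in toluene at 80 °C reduces the C–I bond to CH3, which returns the route at 21.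

**Step 16.** Hydride may be delivered from the α-face, the usual course anti to the angular methyl, if the boron chelate is not fully formed or the ring conformation overrides it. Conjugate reduction is a lesser risk. Fallback: the reduction is moved in front of the ring closure. Setting out from 26, Dess–Martin oxidation gives the open-chain dienone F6 and HF·pyridine the hydroxy dienone F7. The same Et2BOMe/NaBH4 reduction on this conformationally free β-hydroxy ketone should give the 1,3-syn diol F8. Ring-closing metathesis of F8 with the second-generation Grubbs catalyst returns the route at 31.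

**Step 19.** Acylation may also occur at the C10 hydroxyl, or the acetyl group may shift between the 1,3-syn oxygens at C2 and C10, so the site selectivity may be incomplete. Fallback: the acetate is introduced before the C10 carbinol exists. Setting out from 29, whose only secondary hydroxyl is at C2, Ac2O/DMAP gives the 2-acetoxy enone F9. Reduction with NaBH4 and CeCl3 at −78 °C gives both C10 alcohols; the hydride face is not secured here, so the 10α-epimer F10 is separated and the 10β-epimer is reoxidised with MnO2 and recycled. F10 is then taken through the conditions of step 17 to its AgNO3 complex F11, and the conditions of step 18 applied to F11 return the route at 34.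

## Further compounds

F1 | step 5 | trimethylsilyl enol ether of the conjugate adduct (O–C4=C5, quaternary C1) | C[Si](C)(C)OC1=C[C@](C)(COCc2ccc(OC)cc2)[C@H](O[Si](C)(C)C(C)(C)C)C1
F0 | step 18 | none | none
F2 | step 8 | C6 2-bromopropanoate of 15 | C=C(C)C[C@@H](OC(=O)C(C)Br)[C@@H]1C(=O)C[C@@H](O[Si](C)(C)C(C)(C)C)[C@@]1(C)COCc2ccc(OC)cc2
F3 | step 8 | cis-fused α-methyl δ-lactone (both epimers at the new methine) | C=C(C)C[C@H]2OC(=O)C(C)[C@]3(O)C[C@@H](O[Si](C)(C)C(C)(C)C)[C@@](C)(COCc4ccc(OC)cc4)[C@H]23
F4 | step 8 | triol with a 1-hydroxypropan-2-yl group on C4 | C=C(C)C[C@@H](O)[C@@H]1[C@](O)(C(C)CO)C[C@@H](O[Si](C)(C)C(C)(C)C)[C@@]1(C)COCc2ccc(OC)cc2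
F5 | step 8 | primary iodide (1-iodopropan-2-yl group on C4) | C=C(C)C[C@@H](O)[C@@H]1[C@](O)(C(C)CI)C[C@@H](O[Si](C)(C)C(C)(C)C)[C@@]1(C)COCc2ccc(OC)cc2
F6 | step 16 | open-chain dienone (C10 vinyl ketone, 2α-OTBS) | C=C(C)C[C@@H](OC(=O)c2ccc(OC)c(OC)c2)[C@@H]1[C@](O)(C(C)C)C[C@@H](O[Si](C)(C)C(C)(C)C)[C@@]1(C)C(=O)C=C
F7 | step 16 | open-chain 2α-hydroxy dienone | C=C(C)C[C@@H](OC(=O)c2ccc(OC)c(OC)c2)[C@@H]1[C@](O)(C(C)C)C[C@@H](O)[C@@]1(C)C(=O)C=C
F8 | step 16 | open-chain 1,3-syn diol (2α-hydroxy, 10-hydroxy as in 31) | C=C(C)C[C@@H](OC(=O)c2ccc(OC)c(OC)c2)[C@@H]1[C@](O)(C(C)C)C[C@@H](O)[C@@]1(C)[C@@H](O)C=C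
F9 | step 19 | 2α-acetoxy enone | COc1ccc(C(=O)O[C@@H]2CC(C)=CC(=O)[C@]3(C)[C@H](OC(C)=O)C[C@@](O)(C(C)C)[C@@H]23)cc1OC
F10 | step 19 | 2α-acetoxy-10α-hydroxy (Z)-alkene | COc1ccc(C(=O)O[C@@H]2CC(C)=C[C@H](O)[C@]3(C)[C@H](OC(C)=O)C[C@@](O)(C(C)C)[C@@H]23)cc1OC
F11 | step 19 | AgNO3 complex of the (E)-isomer of F10 | COc1ccc(C(=O)O[C@@H]2C/C(C)=C/[C@H](O)[C@]3(C)[C@H](OC(C)=O)C[C@@](O)(C(C)C)[C@@H]23)cc1OC.[Ag+].[O-][N+](=O)[O-]
A1 | alternative 1 | cyclopentane-1,2-dicarbaldehyde (C6 and C10 formyl, 2α-OAc, 4α-OSiEt3) | O=C[C@]1(C)[C@H](OC(C)=O)C[C@@](O[Si](CC)(CC)CC)(C(C)C)[C@H]1C=O
A2 | alternative 1 | 3-iodo-2-(trimethylsilylmethyl)propene | C=C(CI)C[Si](C)(C)C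
A3 | alternative 1 | methylene hydroazulene diol | C=C1C[C@H](O)[C@]2(C)[C@H](OC(C)=O)C[C@@](O[Si](CC)(CC)CC)(C(C)C)[C@H]2[C@H](O)C1
A4 | alternative 2 | acyclic α-diazoketone with secondary C4 silyl ether | [N-]=[N+]=CC(=O)[C@@](C)(CO[Si](C)(C)C(C)(C)C)[C@H](C(=O)OC)[C@H](O[Si](C)(C)C(C)(C)C)C(C)C
A5 | alternative 2 | cyclopentanone with tertiary C4 silyl ether | O=C1C[C@@](O[Si](C)(C)C(C)(C)C)(C(C)C)[C@@H](C(=O)OC)[C@]1(C)CO[Si](C)(C)C(C)(C)C
A6 | alternative 3 | anisole-tethered α-diazoketone | CC(=[N+]=[N-])C(=O)C[C@@](O[Si](CC)(CC)CC)(C(C)C)c1ccc(C)cc1OC
A7 | alternative 3 | methoxy azulenone (cycloheptatriene) | COC1=C2[C@](O[Si](CC)(CC)CC)(C(C)C)CC(=O)[C@@]2(C)C=CC(C)=C1
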